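**Plan**
Numbering is that of germacrane: ring C1–C10, lactone carbons C11–C13, C14 methyl on C10, C15 hydroxymethyl on C4 (TBS = tert-butyldimethylsilyl, PMB = 4-methoxybenzyl).
Retrosynthesis: take off the C8 tiglate and the epoxide oxygen (leaving the E C1=C10 alkene), open the methylene lactone (C12–O6, C11=C13) to a C6 ketone with a C7 oxyethyl arm, then cut C8–C9 while re-joining C1–C6, and last cut C6–C7.
This is possible because the carbocycle holds the Z C4=C5 alkene next to the C6 oxygen and, 1,5 to the C6–C7 enol unit, the E C1=C10 alkene masked as the epoxide: O–C6=C7–C8–C9–C10=C1 is the retron of an oxy-Cope shift of a cyclohexene made of C1–C6.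
Forward: a quinone monoketal becomes the six-membered ring; a cyclic β-bromo enol acetal from cis-butenediol brings C7, C8, C11 and C12 onto the C6 ketone; the anionic oxy-Cope shift gives the ten-membered ring; the lactone ring is then closed and the epoxide added last.
Stereochemistry: C1 from Rh/(R)-BINAP conjugate addition; C3 from Luche reduction then Mitsunobu inversion; the C6 carbinol from addition anti to isopropenyl; C8 from the chair transition state with a ring-locked E enol ether; C7 from kinetic enolate protonation; C6 from chelation-controlled reduction; C1/C10 from peripheral epoxidation.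

Key step: step 13

Remark: the anisylidene carbon of the seven-membered acetal is carried as both epimers from 14 to 23 and is left undefined in those SMILES; it becomes the CH2 of the PMB ether in step 15.
Remark: α/β refer to the usual germacranolide drawing with H-7 α.

Step 1
Reactants: 1 4,4-dimethoxycyclohexa-2,5-dien-1-one; 2 isopropenylboronic acid pinacol ester
Product: 3 (5R)-4,4-dimethoxy-5-(prop-1-en-2-yl)cyclohex-2-en-1-one
Conditions: [RhCl(C2H4)2]2 (2.5 mol%), (R)-BINAP (6 mol%), KOH (0.3 equiv), dioxane/H2O 10:1, 35 °C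
Reagents that add atoms: none
Why: Rhodium-catalysed asymmetric 1,4-addition (Hayashi–Miyaura reaction) of an alkenylboronate to one of the two homotopic enone arms, in which the Rh–(R)-BINAP alkenyl species is expected to choose the enone face as it does for cyclohex-2-enone and so set C5 as R (the later C1), the hindered γ,γ-disubstituted product resisting a second addition.

Step 2
Reactants: 3 (5R)-4,4-dimethoxy-5-(prop-1-en-2-yl)cyclohex-2-en-1-one
Product: 4 (5R)-2-iodo-4,4-dimethoxy-5-(prop-1-en-2-yl)cyclohex-2-en-1-one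
Conditions: I2 (1.5 equiv), pyridine/CH2Cl2 1:1, 0 °C to rt
Reagents that add atoms: iodine, II
Why: α-Iodination of an enone by the iodine–pyridine addition–elimination sequence (conjugate addition of pyridine, iodination of the enolate, loss of pyridinium), with the isolated isopropenyl group untouched and the ketal kept intact by the basic medium.

Step 3
Reactants: 4 (5R)-2-iodo-4,4-dimethoxy-5-(prop-1-en-2-yl)cyclohex-2-en-1-one
Product: 5 (1R,5R)-2-iodo-4,4-dimethoxy-5-(prop-1-en-2-yl)cyclohex-2-en-1-ol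
Conditions: NaBH4, CeCl3·7H2O, MeOH, −78 °C
Reagents that add atoms: none
Why: Luche 1,2-reduction in which hydride should enter on the face away from the isopropenyl group (axial attack, as in the carvone to cis-carveol case), placing OH cis to isopropenyl.

Step 4
Reactants: 5 (1R,5R)-2-iodo-4,4-dimethoxy-5-(prop-1-en-2-yl)cyclohex-2-en-1-ol
Product: 6 (1S,5R)-2-iodo-4,4-dimethoxy-5-(prop-1-en-2-yl)cyclohex-2-en-1-yl 4-nitrobenzoate
Conditions: 4-nitrobenzoic acid, PPh3, DIAD, THF, 0 °C to rt
Reagents that add atoms: 4-nitrobenzoic acid, OC(=O)c1ccc(cc1)[N+](=O)[O-]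
Why: Mitsunobu esterification displaces the alkoxyphosphonium ion by SN2 with inversion, so the oxygen ends trans to isopropenyl, the SN2′ position being shielded by the neighbouring quaternary ketal carbon.

Step 5
Reactants: 6 (1S,5R)-2-iodo-4,4-dimethoxy-5-(prop-1-en-2-yl)cyclohex-2-en-1-yl 4-nitrobenzoate
Product: 7 (1S,5R)-2-iodo-4,4-dimethoxy-5-(prop-1-en-2-yl)cyclohex-2-en-1-ol
Conditions: K2CO3 (cat.), MeOH, 0 °C
Reagents that add atoms: none
Why: Transesterification (methanolysis) of the activated aryl ester by acyl–oxygen cleavage frees the trans allylic alcohol without touching the carbinol centre, and removes an allylic ester that would ionise under the palladium catalysis of the next step.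

Step 6
Reactants: 7 (1S,5R)-2-iodo-4,4-dimethoxy-5-(prop-1-en-2-yl)cyclohex-2-en-1-ol
Product: 8 (1S,5R)-2-(hydroxymethyl)-4,4-dimethoxy-5-(prop-1-en-2-yl)cyclohex-2-en-1-ol
Conditions: Bu3SnCH2OH, Pd(PPh3)4 (5 mol%), dioxane, 90 °C
Reagents that add atoms: (tributylstannyl)methanol, CCCC[Sn](CCCC)(CCCC)CO
Why: Stille coupling of the alkenyl iodide with the hydroxymethylstannane installs C15 with its oxygen in place, the free alcohol and the ketal being tolerated under these neutral conditions.

Step 7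
Reactants: 8 (1S,5R)-2-(hydroxymethyl)-4,4-dimethoxy-5-(prop-1-en-2-yl)cyclohex-2-en-1-ol
Product: 9 bis-TBS ether of (1S,5R)-2-(hydroxymethyl)-4,4-dimethoxy-5-(prop-1-en-2-yl)cyclohex-2-en-1-ol
Conditions: TBSCl (3 equiv), imidazole (6 equiv), DMAP (cat.), DMF, 40 °C
Reagents that add atoms: tert-butyldimethylsilyl chloride, CC(C)(C)[Si](C)(C)Cl
Why: Standard silylation of a primary and a secondary allylic alcohol, with chloride/imidazole chosen over the silyl triflate because the latter would ionise the allylic dimethyl ketal.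

Step 8
Reactants: 9 bis-TBS ether of (1S,5R)-2-(hydroxymethyl)-4,4-dimethoxy-5-(prop-1-en-2-yl)cyclohex-2-en-1-ol
Product: 10 (4S,6R)-4-(TBS-oxy)-3-(TBS-oxymethyl)-6-(prop-1-en-2-yl)cyclohex-2-en-1-one
Conditions: PPTS (10 mol%), acetone/H2O 20:1, rt
Reagents that add atoms: water, O
Why: Acid-catalysed hydrolysis of the allylic dimethyl ketal, the most labile group present, unmasks the C6 ketone under conditions that should neither cleave the TBS ethers nor epimerise the α′ centre that carries the isopropenyl group.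

Step 9
Reactants: 11 (Z)-but-2-ene-1,4-diol; 12 4-methoxybenzaldehyde dimethyl acetal
Product: 13 2-(4-methoxyphenyl)-4,7-dihydro-1,3-dioxepine
Conditions: PPTS (5 mol%), CH2Cl2, 4 Å molecular sieves, rt
Reagents that add atoms: none
Why: Acid-catalysed transacetalisation of a cis-1,4-diol, driven by removal of methanol, closes the seven-membered cyclic acetal.

Step 10
Reactants: 13 2-(4-methoxyphenyl)-4,7-dihydro-1,3-dioxepine
Product: 14 racemic 2-(4-methoxyphenyl)-4,5-dihydro-1,3-dioxepine
Conditions: RuHCl(CO)(PPh3)3 (0.5 mol%), toluene, 110 °C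
Reagents that add atoms: none
Why: Ruthenium hydride-catalysed double-bond migration (hydrometalation then β-hydride elimination) moves the allyl ether alkene into conjugation with oxygen, the cyclic enol ether being the more stable isomer.

Step 11
Reactants: 14 racemic 2-(4-methoxyphenyl)-4,5-dihydro-1,3-dioxepine
Product: 16 racemic 6-bromo-2-(4-methoxyphenyl)-4,5-dihydro-1,3-dioxepine, via dibromide 15 (not isolated)
Conditions: Br2, CH2Cl2, −78 °C; then Et3N (3 equiv), −78 °C to rt
Reagents that add atoms: bromine, BrBr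
Why: Bromine addition to the enol ether followed by amine-induced loss of HBr from the α-bromo ether (the bromination–dehydrobromination used for 3-bromo-4,5-dihydrofuran) puts bromine on the β-carbon, and the ring fixes it trans to the enol oxygen.

Step 12
Reactants: 16 racemic 6-bromo-2-(4-methoxyphenyl)-4,5-dihydro-1,3-dioxepine; 10 (4S,6R)-4-(TBS-oxy)-3-(TBS-oxymethyl)-6-(prop-1-en-2-yl)cyclohex-2-en-1-one
Product: 19 (1R,4S,6R)-4-(TBS-oxy)-3-(TBS-oxymethyl)-1-[2-(4-methoxyphenyl)-4,5-dihydro-1,3-dioxepin-6-yl]-6-(prop-1-en-2-yl)cyclohex-2-en-1-ol, via vinyllithium 17 (not isolated), via organocerium reagent 18 (not isolated)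
Conditions: 16 (1.5 equiv), t-BuLi (3.0 equiv), THF, −95 °C, 10 min; dry CeCl3 (1.6 equiv), −78 °C; then 10, −78 °C; aq. NH4Cl
Reagents that add atoms: none
Why: Bromine–lithium exchange gives a β-lithio enol ether that is kept cold to outrun anti β-elimination and is turned into the less basic organocerium reagent, whose 1,2-addition to the enone without enolisation should occur on the face opposite the neighbouring isopropenyl group, giving the trans-dialkenyl carbinol in which the dioxepine ring locks the enol oxygen trans to the carbinol carbon.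

Step 13
Reactants: 19 (1R,4S,6R)-4-(TBS-oxy)-3-(TBS-oxymethyl)-1-[2-(4-methoxyphenyl)-4,5-dihydro-1,3-dioxepin-6-yl]-6-(prop-1-en-2-yl)cyclohex-2-en-1-ol
Product: 22 3β,15-bis(TBS-oxy)-8β,12-(4-methoxybenzylidenedioxy)-7αH-13-norgermacra-1(10)E,4Z-dien-6-one, via potassium alkoxide 20 (not isolated), via potassium enolate 21 (not isolated)
Conditions: KH (3 equiv), 18-crown-6 (3 equiv), THF, 0 °C to rt; cool to −78 °C, AcOH (10 equiv) in THF
Reagents that add atoms: none
Why: KH with 18-crown-6 gives the dissociated potassium alkoxide 20, whose C6–O(−) bond weakens the allylic C1–C6 σ bond so that the [3,3] sigmatropic shift (anionic oxy-Cope rearrangement of a trans-1,2-dialkenylcyclohexanol, the closest known reaction type) forms C8–C9 and breaks C1–C6 far below the temperature of the neutral process. The ten-membered ring arises by ring expansion, that is by bond reorganisation inside a six-membered chair transition state made of C8, C7, C6, C1, C10 and C9, not by an end-to-end cyclisation. C8 is set in that transition state: the two alkenyl groups are trans-diequatorial on the cyclohexene, which fixes the sense of the chair, and the dioxepine ring holds the enol ether oxygen trans to C6 and hence equatorial on C8, so the configuration of C1 and C6 is handed on to C8 (8β-O) before both become trigonal. C7 is set when enolate 21 is protonated: its C6=C7 bond is trans within the ring and cannot turn through it, so acetic acid at −78 °C should add to the outer face, anti to the new C8–C9 bond, giving the cis-fused acetal with 7α-H. The step needs chair over boat selectivity (E C1=C10, with Z C4=C5 carried over from the six-membered ring) and survival of the β-alkoxy enolate; the first is secured by the trans relationship of the alkenyl groups, the second by the seven-membered acetal ring, which keeps the C8–O bond near the nodal plane of the enolate, and by the cold quench.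

Step 14
Reactants: 22 3β,15-bis(TBS-oxy)-8β,12-(4-methoxybenzylidenedioxy)-7αH-13-norgermacra-1(10)E,4Z-dien-6-one
Product: 23 3β,15-bis(TBS-oxy)-8β,12-(4-methoxybenzylidenedioxy)-13-norgermacra-1(10)E,4Z-dien-6α-ol
Conditions: Zn(BH4)2, Et2O, −30 °C
Reagents that add atoms: none
Why: Zinc borohydride reduces the enone 1,2 without base, and chelation of zinc between the C6 carbonyl and the C8 acetal oxygen with hydride delivery to the exposed face anti to the C7 side chain should give the 6α alcohol (chelation-controlled reduction of a β-alkoxy ketone).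

Step 15
Reactants: 23 3β,15-bis(TBS-oxy)-8β,12-(4-methoxybenzylidenedioxy)-13-norgermacra-1(10)E,4Z-dien-6α-ol
Product: 24 3β,15-bis(TBS-oxy)-8β-(PMB-oxy)-13-norgermacra-1(10)E,4Z-diene-6α,12-diol
Conditions: DIBAL-H (5 equiv), CH2Cl2, −78 to 0 °C; aq. potassium sodium tartrate
Reagents that add atoms: none
Why: Reductive opening of a 4-methoxybenzylidene acetal, in which the aluminium reagent binds the less hindered primary oxygen and cleaves that C–O bond, so hydride leaves the PMB group on the secondary C8 oxygen and frees C12–OH, both acetal epimers converging on one product.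

Step 16
Reactants: 24 3β,15-bis(TBS-oxy)-8β-(PMB-oxy)-13-norgermacra-1(10)E,4Z-diene-6α,12-diol
Product: 27 3β,15-bis(TBS-oxy)-8β-(PMB-oxy)-13-norgermacra-1(10)E,4Z-dien-6α,12-olide, via hydroxy aldehyde 25 (not isolated), via lactol 26 (not isolated)
Conditions: TEMPO (20 mol%), PhI(OAc)2 (2.5 equiv), CH2Cl2, rt
Reagents that add atoms: none
Why: Oxoammonium (TEMPO) oxidation takes the primary alcohol first, the aldehyde closes at once to the five-membered lactol with the 6α-OH, and a second oxidation gives the trans-fused γ-lactone (oxidative lactonisation of a 1,4-diol).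

Step 17
Reactants: 27 3β,15-bis(TBS-oxy)-8β-(PMB-oxy)-13-norgermacra-1(10)E,4Z-dien-6α,12-olide
Product: 31 3β,15-bis(TBS-oxy)-8β-(PMB-oxy)germacra-1(10)E,4Z,11(13)-trien-6α,12-olide, via lithium enolate 28 (not isolated), via Mannich base 29 (not isolated), via ammonium iodide 30 (not isolated)
Conditions: LiHMDS, THF, −78 °C; CH2=NMe2+ I−, −78 to 0 °C; MeI, MeOH, rt; DBU, CH2Cl2, rt
Reagents that add atoms: N,N-dimethylmethyleneiminium iodide, C=[N+](C)C.[I-]
Why: Eschenmoser methylenation, that is Mannich reaction of the lactone enolate with the iminium salt, quaternisation and E1cB loss of trimethylamine, gives the exocyclic methylene without a leaving group β to the enolate being present.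

Step 18
Reactants: 31 3β,15-bis(TBS-oxy)-8β-(PMB-oxy)germacra-1(10)E,4Z,11(13)-trien-6α,12-olide
Product: 32 3β,15-bis(TBS-oxy)-8β-hydroxygermacra-1(10)E,4Z,11(13)-trien-6α,12-olide
Conditions: DDQ (1.5 equiv), CH2Cl2/pH 7 buffer 10:1, 0 °C
Reagents that add atoms: none
Why: Oxidative PMB ether cleavage by hydride abstraction from the electron-rich benzylic position and hydrolysis of the oxocarbenium ion, under neutral conditions that spare the silyl ethers, the diene and the methylene lactone.

Step 19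
Reactants: 32 3β,15-bis(TBS-oxy)-8β-hydroxygermacra-1(10)E,4Z,11(13)-trien-6α,12-olide; 33 tigloyl chloride
Product: 34 3β,15-bis(TBS-oxy)-8β-tigloyloxygermacra-1(10)E,4Z,11(13)-trien-6α,12-olide
Conditions: pyridine, DMAP (cat.), CH2Cl2, 0 °C to rt
Reagents that add atoms: none
Why: DMAP-catalysed acylation of the only free hydroxyl, with pyridine as a base too weak to make the vinylketene that would deconjugate or isomerise the E-2-methylbut-2-enoyl group.

Step 20
Reactants: 34 3β,15-bis(TBS-oxy)-8β-tigloyloxygermacra-1(10)E,4Z,11(13)-trien-6α,12-olide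
Product: 35 1β,10α-epoxy-3β,15-bis(TBS-oxy)-8β-tigloyloxygermacra-4Z,11(13)-dien-6α,12-olide
Conditions: mCPBA (1.05 equiv), NaHCO3, CH2Cl2, −20 to 0 °C
Reagents that add atoms: 3-chloroperoxybenzoic acid, OOC(=O)c1cccc(Cl)c1
Why: Prilezhaev epoxidation picks the strained, electron-rich E-trisubstituted C1=C10 alkene over the hindered C4=C5 alkene and the two conjugated ones, and peripheral attack on the usual germacranolide conformer (C14 on the β face) should give the 1β,10α-epoxide (1R,10R).

Step 21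
Reactants: 35 1β,10α-epoxy-3β,15-bis(TBS-oxy)-8β-tigloyloxygermacra-4Z,11(13)-dien-6α,12-olide
Product: 36 CNP0187917.2, (1R,3S,6R,7R,8R,10R)-1β,10α-epoxy-3β,15-dihydroxy-8β-tigloyloxygermacra-4Z,11(13)-dien-6α,12-olide
Conditions: HF·pyridine, excess pyridine, THF, 0 °C to rt
Reagents that add atoms: none
Why: Fluoride-mediated desilylation with buffered HF·pyridine removes both TBS groups without the basicity that would add to the methylene lactone or move the ester and without free acid that would open the epoxide transannularly.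

**Compound list**
1 | 4,4-dimethoxycyclohexa-2,5-dien-1-one | COC1(OC)C=CC(=O)C=C1 | starting material
2 | isopropenylboronic acid pinacol ester | CC(=C)B1OC(C)(C)C(C)(C)O1 | starting material
3 | (5R)-4,4-dimethoxy-5-(prop-1-en-2-yl)cyclohex-2-en-1-one | COC1(OC)C=CC(=O)C[C@@H]1C(C)=C | intermediate
4 | (5R)-2-iodo-4,4-dimethoxy-5-(prop-1-en-2-yl)cyclohex-2-en-1-one | COC1(OC)C=C(I)C(=O)C[C@@H]1C(C)=C | intermediate
5 | (1R,5R)-2-iodo-4,4-dimethoxy-5-(prop-1-en-2-yl)cyclohex-2-en-1-ol (OH cis to isopropenyl) | COC1(OC)C=C(I)[C@H](O)C[C@@H]1C(C)=C | intermediate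
6 | (1S,5R)-2-iodo-4,4-dimethoxy-5-(prop-1-en-2-yl)cyclohex-2-en-1-yl 4-nitrobenzoate | COC1(OC)C=C(I)[C@@H](OC(=O)c2ccc(cc2)[N+](=O)[O-])C[C@@H]1C(C)=C | intermediate
7 | (1S,5R)-2-iodo-4,4-dimethoxy-5-(prop-1-en-2-yl)cyclohex-2-en-1-ol (OH trans to isopropenyl) | COC1(OC)C=C(I)[C@@H](O)C[C@@H]1C(C)=C | intermediate
8 | (1S,5R)-2-(hydroxymethyl)-4,4-dimethoxy-5-(prop-1-en-2-yl)cyclohex-2-en-1-ol | COC1(OC)C=C(CO)[C@@H](O)C[C@@H]1C(C)=C | intermediate
9 | bis-TBS ether of 8 | COC1(OC)C=C(CO[Si](C)(C)C(C)(C)C)[C@@H](O[Si](C)(C)C(C)(C)C)C[C@@H]1C(C)=C | intermediate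
10 | (4S,6R)-4-(TBS-oxy)-3-(TBS-oxymethyl)-6-(prop-1-en-2-yl)cyclohex-2-en-1-one | O=C1C=C(CO[Si](C)(C)C(C)(C)C)[C@@H](O[Si](C)(C)C(C)(C)C)C[C@@H]1C(C)=C | intermediate
11 | (Z)-but-2-ene-1,4-diol | OC/C=C\CO | starting material
12 | 4-methoxybenzaldehyde dimethyl acetal | COC(OC)c1ccc(OC)cc1 | starting material
13 | 2-(4-methoxyphenyl)-4,7-dihydro-1,3-dioxepine | COc1ccc(cc1)C1OCC=CCO1 | intermediate
14 | racemic 2-(4-methoxyphenyl)-4,5-dihydro-1,3-dioxepine | COc1ccc(cc1)C1OCCC=CO1 | intermediate
15 | trans-6,7-dibromo-2-(4-methoxyphenyl)-1,3-dioxepane | COc1ccc(cc1)C1OCCC(Br)C(Br)O1 | intermediate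
16 | racemic 6-bromo-2-(4-methoxyphenyl)-4,5-dihydro-1,3-dioxepine | COc1ccc(cc1)C1OCCC(Br)=CO1 | intermediate
17 | [2-(4-methoxyphenyl)-4,5-dihydro-1,3-dioxepin-6-yl]lithium | [Li]C1=COC(OCC1)c1ccc(OC)cc1 | intermediate
18 | dichloro[2-(4-methoxyphenyl)-4,5-dihydro-1,3-dioxepin-6-yl]cerium | Cl[Ce](Cl)C1=COC(OCC1)c1ccc(OC)cc1 | intermediate
19 | (1R,4S,6R)-4-(TBS-oxy)-3-(TBS-oxymethyl)-1-[2-(4-methoxyphenyl)-4,5-dihydro-1,3-dioxepin-6-yl]-6-(prop-1-en-2-yl)cyclohex-2-en-1-ol | O[C@]1(C2=COC(c3ccc(OC)cc3)OCC2)C=C(CO[Si](C)(C)C(C)(C)C)[C@@H](O[Si](C)(C)C(C)(C)C)C[C@@H]1C(C)=C | intermediate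
20 | potassium alkoxide of 19 | [K+].[O-][C@]1(C2=COC(c3ccc(OC)cc3)OCC2)C=C(CO[Si](C)(C)C(C)(C)C)[C@@H](O[Si](C)(C)C(C)(C)C)C[C@@H]1C(C)=C | intermediate
21 | potassium 6(7)-enolate of 22 (C5 and C8 trans across C6=C7) | [K+].C1/C=C(\C)C[C@H]2OC(c3ccc(OC)cc3)OCC/C2=C(/[O-])\C=C(\CO[Si](C)(C)C(C)(C)C)[C@H]1O[Si](C)(C)C(C)(C)C | intermediate
22 | 3β,15-bis(TBS-oxy)-8β,12-(4-methoxybenzylidenedioxy)-7αH-13-norgermacra-1(10)E,4Z-dien-6-one | O=C1/C=C(/CO[Si](C)(C)C(C)(C)C)[C@@H](O[Si](C)(C)C(C)(C)C)C/C=C(\C)C[C@H]2OC(c3ccc(OC)cc3)OCC[C@@H]12 | intermediate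
23 | 3β,15-bis(TBS-oxy)-8β,12-(4-methoxybenzylidenedioxy)-13-norgermacra-1(10)E,4Z-dien-6α-ol | O[C@@H]1/C=C(/CO[Si](C)(C)C(C)(C)C)[C@@H](O[Si](C)(C)C(C)(C)C)C/C=C(\C)C[C@H]2OC(c3ccc(OC)cc3)OCC[C@@H]12 | intermediate
24 | 3β,15-bis(TBS-oxy)-8β-(PMB-oxy)-13-norgermacra-1(10)E,4Z-diene-6α,12-diol | O[C@@H]1/C=C(/CO[Si](C)(C)C(C)(C)C)[C@@H](O[Si](C)(C)C(C)(C)C)C/C=C(\C)C[C@@H](OCc2ccc(OC)cc2)[C@H]1CCO | intermediate
25 | 3β,15-bis(TBS-oxy)-6α-hydroxy-8β-(PMB-oxy)-13-norgermacra-1(10)E,4Z-dien-12-al | O[C@@H]1/C=C(/CO[Si](C)(C)C(C)(C)C)[C@@H](O[Si](C)(C)C(C)(C)C)C/C=C(\C)C[C@@H](OCc2ccc(OC)cc2)[C@H]1CC=O | intermediate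
26 | 6α,12-lactol of 25 (both anomers) | OC1O[C@@H]2/C=C(/CO[Si](C)(C)C(C)(C)C)[C@@H](O[Si](C)(C)C(C)(C)C)C/C=C(\C)C[C@@H](OCc3ccc(OC)cc3)[C@H]2C1 | intermediate
27 | 3β,15-bis(TBS-oxy)-8β-(PMB-oxy)-13-norgermacra-1(10)E,4Z-dien-6α,12-olide | O=C1O[C@@H]2/C=C(/CO[Si](C)(C)C(C)(C)C)[C@@H](O[Si](C)(C)C(C)(C)C)C/C=C(\C)C[C@@H](OCc3ccc(OC)cc3)[C@H]2C1 | intermediate
28 | lithium enolate of 27 | [Li+].[O-]C=1O[C@@H]2/C=C(/CO[Si](C)(C)C(C)(C)C)[C@@H](O[Si](C)(C)C(C)(C)C)C/C=C(\C)C[C@@H](OCc3ccc(OC)cc3)[C@H]2C=1 | intermediate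
29 | 11-(dimethylaminomethyl) derivative of 27 (both C11 epimers) | O=C1O[C@@H]2/C=C(/CO[Si](C)(C)C(C)(C)C)[C@@H](O[Si](C)(C)C(C)(C)C)C/C=C(\C)C[C@@H](OCc3ccc(OC)cc3)[C@H]2C1CN(C)C | intermediate
30 | trimethylammonium iodide of 29 | [I-].O=C1O[C@@H]2/C=C(/CO[Si](C)(C)C(C)(C)C)[C@@H](O[Si](C)(C)C(C)(C)C)C/C=C(\C)C[C@@H](OCc3ccc(OC)cc3)[C@H]2C1C[N+](C)(C)C | intermediate
31 | 3β,15-bis(TBS-oxy)-8β-(PMB-oxy)germacra-1(10)E,4Z,11(13)-trien-6α,12-olide | O=C1O[C@@H]2/C=C(/CO[Si](C)(C)C(C)(C)C)[C@@H](O[Si](C)(C)C(C)(C)C)C/C=C(\C)C[C@@H](OCc3ccc(OC)cc3)[C@H]2C1=C | intermediate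
32 | 3β,15-bis(TBS-oxy)-8β-hydroxygermacra-1(10)E,4Z,11(13)-trien-6α,12-olide | O=C1O[C@@H]2/C=C(/CO[Si](C)(C)C(C)(C)C)[C@@H](O[Si](C)(C)C(C)(C)C)C/C=C(\C)C[C@@H](O)[C@H]2C1=C | intermediate
33 | tigloyl chloride, (E)-2-methylbut-2-enoyl chloride | C/C=C(\C)C(Cl)=O | starting material
34 | 3β,15-bis(TBS-oxy)-8β-tigloyloxygermacra-1(10)E,4Z,11(13)-trien-6α,12-olide | O=C1O[C@@H]2/C=C(/CO[Si](C)(C)C(C)(C)C)[C@@H](O[Si](C)(C)C(C)(C)C)C/C=C(\C)C[C@@H](OC(=O)/C(C)=C/C)[C@H]2C1=C | intermediate
35 | 1β,10α-epoxy-3β,15-bis(TBS-oxy)-8β-tigloyloxygermacra-4Z,11(13)-dien-6α,12-olide | O=C1O[C@@H]2/C=C(/CO[Si](C)(C)C(C)(C)C)[C@@H](O[Si](C)(C)C(C)(C)C)C[C@H]3O[C@]3(C)C[C@@H](OC(=O)/C(C)=C/C)[C@H]2C1=C | intermediate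
36 | CNP0187917.2, (1R,3S,6R,7R,8R,10R)-1β,10α-epoxy-3β,15-dihydroxy-8β-tigloyloxygermacra-4Z,11(13)-dien-6α,12-olide | C=C1C(=O)O[C@@H]2/C=C(/CO)[C@@H](O)C[C@H]3O[C@]3(C)C[C@@H](OC(=O)/C(C)=C/C)[C@@H]12 | target

**Count**
Total steps: 21. Longest linear sequence: 18 steps (steps 1–8, then 12–21); the acetal branch (steps 9–11) joins at step 12.

**Steps most likely to fail**

Step 12. The β-lithio enol ether may open by anti β-elimination of the ring oxygen before it is trapped, and the carbanion may enolise the enone or add on the face syn to isopropenyl. The fallback avoids the lithium species altogether and sets out from 14 (with 10 as partner). ICl in CH2Cl2 at −78 °C should add across the enol ether to give trans-7-chloro-6-iodo-2-(4-methoxyphenyl)-1,3-dioxepane F1. Et3N should then remove HCl to give 6-iodo-2-(4-methoxyphenyl)-4,5-dihydro-1,3-dioxepine F2. Iodine–magnesium exchange with iPrMgCl·LiCl in THF at −30 °C should give the less elimination-prone [2-(4-methoxyphenyl)-4,5-dihydro-1,3-dioxepin-6-yl]magnesium chloride F3. Addition of F3 to 10 in the presence of LaCl3·2LiCl and aqueous work-up would return to the route at 19.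

Step 13. The potassium enolate may expel the C8 acetal oxygen by E1cB elimination while it waits at the rearrangement temperature or during the quench, and C7 may be protonated without face control. The fallback sets out from 19 and keeps the same rearrangement, but the cold solution of the enolate is treated with Me3SiCl/Et3N at −78 °C instead of acid. The enolate is thereby taken out as the neutral 6-trimethylsilyloxy-germacra-1(10)E,4Z,6Z-triene F4, which can be handled and purified without base. C7 is then set in a separate protodesilylation of F4 with Et3N·3HF in THF at −40 °C, which never passes through a free enolate, and this comes back to the route at 22.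

Step 14. Hydride may be delivered to the other face of the ten-membered enone if the ring reacts through a conformer in which zinc chelation is not possible, which would give the wrong C6 configuration for a trans-fused lactone. The fallback sets out from 22 and corrects C6 by substitution rather than by reagent choice. The 6β alcohol, 3β,15-bis(TBS-oxy)-8β,12-(4-methoxybenzylidenedioxy)-13-norgermacra-1(10)E,4Z-dien-6β-ol F5, obtained from whichever hydride source favours it (for example NaBH4/CeCl3 in MeOH), is subjected to Mitsunobu esterification with 4-nitrobenzoic acid, PPh3 and DIAD. This should give the inverted 6α 4-nitrobenzoate F6, and K2CO3 in MeOH would then return to the route at 23.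

**Further compounds**
F1 | step 12 | trans-7-chloro-6-iodo-2-(4-methoxyphenyl)-1,3-dioxepane | COc1ccc(cc1)C1OCCC(I)C(Cl)O1
F2 | step 12 | 6-iodo-2-(4-methoxyphenyl)-4,5-dihydro-1,3-dioxepine | COc1ccc(cc1)C1OCCC(I)=CO1
F3 | step 12 | [2-(4-methoxyphenyl)-4,5-dihydro-1,3-dioxepin-6-yl]magnesium chloride | Cl[Mg]C1=COC(OCC1)c1ccc(OC)cc1
F4 | step 13 | 3β,15-bis(TBS-oxy)-6-trimethylsilyloxy-8β,12-(4-methoxybenzylidenedioxy)-13-norgermacra-1(10)E,4Z,6Z-triene | C1/C=C(\C)C[C@H]2OC(c3ccc(OC)cc3)OCC/C2=C(/O[Si](C)(C)C)\C=C(\CO[Si](C)(C)C(C)(C)C)[C@H]1O[Si](C)(C)C(C)(C)C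
F5 | step 14 | 3β,15-bis(TBS-oxy)-8β,12-(4-methoxybenzylidenedioxy)-13-norgermacra-1(10)E,4Z-dien-6β-ol | O[C@H]1/C=C(/CO[Si](C)(C)C(C)(C)C)[C@@H](O[Si](C)(C)C(C)(C)C)C/C=C(\C)C[C@H]2OC(c3ccc(OC)cc3)OCC[C@@H]12
F6 | step 14 | 6α 4-nitrobenzoate of 23 | O=C(O[C@@H]1/C=C(/CO[Si](C)(C)C(C)(C)C)[C@@H](O[Si](C)(C)C(C)(C)C)C/C=C(\C)C[C@H]2OC(c3ccc(OC)cc3)OCC[C@@H]12)c1ccc(cc1)[N+](=O)[O-]
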